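## The problem

The target 20 is a labdane (ring A = C1–C5 and C10, ring B = C5–C10). Its decalin is cis-fused, with H5 and the C10 methyl group both on the β face. Five stereocentres must be set: quaternary C10, C5, the 6α carbinol, the 2α carbinol and quaternary C4. C4 carries the C18 methyl group (α) and the acetoxymethyl carbon C19 (β, cis to the C10 methyl). C10, C5 and C6 are contiguous on ring B and can be made in one stereochemical event. Once they stand, C5 and C10 can direct the closure that creates C4, and the folded bicycle can direct a hydride to C2, so only one absolute induction is needed. The tetrasubstituted C8=C9 alkene lies between quaternary C10 and the C8 methyl group and holds the two-carbon link to the butenolide; its position must be fixed regiospecifically, because nothing would steer an equilibration. The sensitive groups are the butenolide (base, hydride, nucleophiles), the one primary acetate beside two free secondary alcohols, and any intermediate with a carbonyl group next to C5, which could leak into the trans series or expel the C6 oxygen. The key step is opened by the chain O–C2–C3–C4–C19–O: C3–C4 is the central bond of a 1,4-dioxygenated unit and joins the β-carbons of two enol ethers, two donor carbons that can be united only after electrons are removed.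

## Retrosynthesis

**C12–C13 (20 ⇒ 19 ⇒ 18 + 17).**
- After removal of the two silyl groups (19), the sp3–sp2 bond between the ethylene link and the lactone is cut. This gives alkylborane 18, made in the flask from diene 16, and commercial 4-bromofuran-2(5H)-one 17.
- Cutting here, rather than at C11–C12 or inside the lactone, keeps the fragile butenolide out of every earlier step and brings it in as an intact ring.
- The forward B-alkyl Suzuki–Miyaura coupling must spare an acetate and two silyl ethers. The hydroboration must choose the monosubstituted C11=C12 alkene of 16 over C8=C9.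

**C9–C11 (16 ⇒ 15 ⇒ 14 ⇒ 13).**
- The vinyl group is removed to give enol triflate 15.
- The enolate 14 behind it is traced to enone 13 (C7=C8–C9=O) by 1,4-addition of hydride.
- The neighbouring plan is a C9 ketone that is methylated at C8 and then enolised towards the more substituted side. It needs more steps and leaves the alkene position to the base. The enone already holds the C8 methyl group and defines the enolate.
- 13 has no side chain and only one carbonyl group.

**Ring A oxidation levels (13 ⇒ 12 ⇒ 11 ⇒ 10 ⇒ 9).**
- No skeletal bond is cut.
- The three hydroxy groups are told apart as follows: O6 is silylated from the start, O19 is primary, and O2 is an axial, flanked secondary alcohol.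
- Both O2 and O19 come from keto aldehyde 10, the hydrolysed form of bis(dimethyl acetal) 9.
- The forward reduction must deliver hydride to the β face of C2 and leave the hindered enone alone.

**C3–C4, the key cut (9 ⇒ 8).**
- Opening ring A at C3–C4 gives ring B bis(methyl enol ether) 8.
- A cut at C4–C5 or C1–C10 would ask an enolate or a cation to build a quaternary carbon next to another fully substituted centre. The C3–C4 cut uses an unhindered CH2 terminus as nucleophile and returns both oxygenated carbons at useful oxidation levels.
- The precursor loses one ring and the hardest stereocentre.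
- The forward reaction needs one face of planar C4.

**Reconnection C2=C19 (8 ⇒ 7 ⇒ 6 ⇒ 5).**
- Both enol ethers come from acetals (7) by loss of methanol, and the acetals from 1,6-keto aldehyde 6. A 1,6-dicarbonyl compound is a cleaved cyclohexene, so C2 and C19 are rejoined in bicycle 5, whose temporary ring T (C10–C1–C2=C19–C4–C5) holds the two arms cis.
- The neighbouring plan puts an acetyl group on C5 and an ester arm on C10, extended by Wittig methoxymethylenation and Cp2Ti(μ-Cl)(μ-CH2)AlMe2. It was set aside for three reasons:
  - A C4 ketone makes H5 acidic, with the C6 oxygen in the β-position.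
  - The titanium reagent does not tolerate a C9 carbonyl group.
  - CH3 and CH2CO2Me on C10 are too alike to relay configuration to C5 and C6.
- In 6 the carbonyl groups are one atom further from C5, and no carbon is removed and put back.

**C6 carbinol (5 ⇒ 4 ⇒ 3).**
- The silyl ether goes back to alcohol 4 and to enedione 3.
- Every oxygen electrophile would reach C6 trans to the C4 arm, so the cis relation is best made by bringing hydrogen in last, from the convex face of a folded bicycle.
- The reduction must distinguish C6=O (flanked by two C–H) from C9=O (flanked by C10 and the C8 methyl).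

**C5–C4 and C10–C1 (3 ⇒ 1 + 2).**
- A Diels–Alder cut gives 2,6-dimethyl-1,4-benzoquinone 1 and (E)-2-methylpenta-1,3-diene 2, which together hold all fourteen carbons of the bicyclic core.
- Suprafacial addition makes H5 and the C10 methyl cis.
- The reaction needs the orientation in which the CH2 terminus of 2 bonds to the methyl-bearing quinone carbon, and one enantiotopic face. A chiral Lewis acid on the less hindered carbonyl oxygen can provide both.

## Roads not taken

**Alternative 1:** the cut is C5–C10 plus C6–C7.
- *Forward step:* a C7=C8–C9=C10 diene adds within the molecule to a (Z)-C5=C6 alkenylboronate tethered through C1–C4, giving octalin boronate A1.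
- *Merits:*
  - Both rings, two C–C bonds and C5, C6 and C10 arise in one suprafacial step.
  - The Z geometry becomes the cis relation of C4 and boron, and C–B oxidation with retention gives 6α-OH.
  - C8=C9 appears in place, with the side-chain carbons attached.
  - In complexity per step this road is better than the chosen one, whose key step makes one bond, one ring and one stereocentre.
- *Weak points:*
  - C10 is a fully substituted diene terminus, so CH3 or C1 must point inwards in the s-cis form, buttressed by the C8 and C9 substituents.
  - The dienophile is only weakly activated and hangs on quaternary C4, so strong heating is to be expected.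
  - A four-atom tether gives little bias between cis and trans fusion.
  - The C9=C10 geometry, C2 and quaternary C4 must all be set in an open chain.
- *Comparison:* the chosen plan sets the same three centres with an activated quinone under catalyst control at low temperature, and it builds C4 on a ring template.

**Alternative 2:** the cut is C6–C7.
- *Forward step:* CrCl2 turns a C7 allylic bromide on the C10 arm into an allylchromium species that adds to the formyl carbon C6 on C5, giving A2, the 2-O-silyl ether of the target.
- *Merits:*
  - Divalent chromium tolerates the acetate and the butenolide.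
  - The product is one desilylation from 20, far shorter than the eight steps that follow the chosen key step.
- *Weak points:*
  - Allylchromium reagents bond through the γ-carbon, here fully substituted C9, where closure would give a four-membered ring. The required α-attack runs against the normal course.
  - The stereodefined tetrasubstituted alkene must be built on neopentyl C10.
  - The aldehyde sits between two quaternary carbons on an epimerisable C5.
  - No ordered transition state fixes C6.
- *Comparison:* the chosen plan offers standard reactions after its key step and a C6 centre set by simple convex-face hydride delivery.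

**Alternative 3:** the cut is C4–C5.
- *Forward step:* BF3·OEt2 opens a tethered 2,2-disubstituted epoxide at C4, and enol silane carbon C5 attacks with inversion, giving hydroxy ketone A3.
- *Merits:*
  - C4 would be set stereospecifically from a reagent-made epoxide. In principle this is more secure than the conformational control relied on here.
  - C19–OH is released free and already distinct from O2.
  - The C6 ketone invites convex-face reduction.
- *Weak points:*
  - Such epoxides ionise at the tertiary carbon under BF3·OEt2, which erodes inversion and opens the Meinwald rearrangement to an aldehyde.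
  - The enol silane must point towards the hindered C5 side.
  - A3 keeps an epimerisable C5 beside the ketone.
  - The dioxolane and the silyl ether face a strong Lewis acid.
  - The C8 methyl group and the alkene still have to be added.
- *Comparison:* the chosen plan offers buffered, nearly neutral conditions, a C5 that is never α to a carbonyl group, and a ring B that carries the C8 methyl group from the first step.

Key step: step 6

Convention: labdane numbering is used for all compounds; β means the face of the C10 methyl group (C20), α the opposite face.

Assumption: the (R)-oxazaborolidinium catalyst of step 1 is taken to expose the quinone face that leads to 3. This follows the accepted binding model, with boron on the carbonyl oxygen flanked by vinylic C–H. The (S)-catalyst is equally available if the sense proves opposite.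

## Steps

Step 1
Reactants: 1 2,6-dimethyl-1,4-benzoquinone; 2 (E)-2-methylpenta-1,3-diene
Product: 3 (4aR,5R,8aS)-2,5,7,8a-tetramethyl-4a,5,8,8a-tetrahydronaphthalene-1,4-dione (cis-fused; C8a = C10, C4a = C5, C4 = C6, C1 = C9, C5 = C4, C6 = C19, C7 = C2, C8 = C1)
Conditions: (R)-3,3-diphenyl-1-(2-methylphenyl)tetrahydro-1H,3H-pyrrolo[1,2-c][1,3,2]oxazaborole (20 mol%), HN(SO2CF3)2 (18 mol%), CH2Cl2, −78 to −40 °C
Reagents that add atoms: none
Why: Catalytic enantioselective Diels–Alder reaction of a quinone; the cationic boron binds the less hindered and more basic carbonyl oxygen (future C6=O), which makes the methyl-bearing β-carbon (future C10) the electrophilic end, and the CH2 terminus of 2, whose coefficient is raised by both methyl groups, bonds there for electronic and steric reasons alike. Suprafacial addition sets H5 and the C10 methyl cis and the catalyst face sets the absolute configuration; the endo-derived C4 centre is erased in step 5.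

Step 2
Reactants: 3 Diels–Alder adduct
Product: 4 (4S,4aR,5R,8aS)-4-hydroxy-2,5,7,8a-tetramethyl-4a,5,8,8a-tetrahydronaphthalen-1(4H)-one (6α-alcohol)
Conditions: NaBH4, CeCl3·7H2O, MeOH/CH2Cl2, −78 °C
Reagents that add atoms: none
Why: Luche 1,2-reduction; C6=O lies between C5–H and C7–H whereas C9=O is screened by quaternary C10 and the C8 methyl, so only C6 should react. The bicycle is folded and ring T blocks the α face, so hydride enters from the convex β face and the hydroxy group ends α, cis to C4.

Step 3
Reactants: 4 6α-alcohol
Product: 5 6α-tert-butyldimethylsilyl ether of 4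
Conditions: t-BuMe2SiOTf, 2,6-lutidine, CH2Cl2, 0 °C
Reagents that add atoms: tert-butyldimethylsilyl triflate, CC(C)(C)[Si](C)(C)OS(=O)(=O)C(F)(F)F
Why: Silyl triflate silylation copes with a hindered concave alcohol. The group must outlast mild acid and fall to fluoride at the end; a free 6-OH would close a lactol on C19 after the cleavage.

Step 4
Reactants: 5 6α-silyl ether
Product: 7 ring B bis(dimethyl acetal): 4-(TBSO)-5-(1,1-dimethoxypropan-2-yl)-6-(2,2-dimethoxypropyl)-2,6-dimethylcyclohex-2-en-1-one with both arms and OTBS on the α face, via keto aldehyde 6 (not isolated)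
Conditions: O3, CH2Cl2/MeOH, −78 °C (Sudan Red 7B end point); Me2S, to rt; then HC(OMe)3, pyridinium p-toluenesulfonate (cat.), 40 °C
Reagents that add atoms: ozone, [O-][O+]=O; trimethyl orthoformate, COC(OC)OC
Why: Chemoselective ozonolysis: the trisubstituted C2=C19 alkene is much more electron-rich than the enone alkene, and reductive work-up gives the C2 methyl ketone and the C19 aldehyde. Orthoformate acetalisation in the same flask protects both before any aldol closure, while the hindered conjugated C9 carbonyl should not ketalise. C5, C6 and C10 are untouched and C4 is of no consequence.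

Step 5
Reactants: 7 ring B bis(dimethyl acetal)
Product: 8 ring B bis(methyl enol ether): 4-(TBSO)-5-[(E)-1-methoxyprop-1-en-2-yl]-6-(2-methoxyprop-2-en-1-yl)-2,6-dimethylcyclohex-2-en-1-one
Conditions: Me3SiOTf (2.4 equiv), i-Pr2NEt (3 equiv), CH2Cl2, −40 to 0 °C; aq. NaHCO3, basic alumina
Reagents that add atoms: none
Why: Silyl-triflate-induced loss of methanol from acetals (oxocarbenium ion, then deprotonation by the hindered amine), which is known to favour the less substituted enol ether. The C2 ion loses a proton from the C3 methyl rather than from neopentyl C1H2, and the C19 ion can only lose H4. The ketal ionises first, so a C2 cation and a C4 nucleophile hardly coexist.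

Step 6
Reactants: 8 ring B bis(methyl enol ether)
Product: 9 cis-decalin bis(dimethyl acetal): C2 dimethyl ketal, C19 dimethyl acetal on the β face of C4, C18 methyl α, 6α-OTBS, C7=C8–C9=O enone
Conditions: reticulated vitreous carbon anode, Pt cathode, undivided cell, constant current, 2.2 F/mol, 0.1 M LiClO4, MeOH/THF 1:1, 2,6-lutidine (4 equiv), rt
Reagents that add atoms: methanol, CO
Why: The trisubstituted C4=C19 enol ether is the most easily oxidised group and loses one electron at the anode to give a radical cation with an electrophilic C4; the terminal carbon C3 of the 2-methoxyallyl group bonds to it, methanol captures the C2 oxocarbenium ion, the C19 α-methoxy radical gives up a second electron and is captured by methanol too, and 2,6-lutidine carries the protons to the cathode, where hydrogen is evolved. The closest known reaction type is the intramolecular anodic coupling of two enol ethers in methanol, which forms six-membered rings and quaternary carbons. Ring A closes in a chair-like array, 6-exo with respect to C4=C19 and 6-endo with respect to C2=C3; polarity dictates the endo mode, since only bonding through C3 leaves the charge on oxygen-stabilised C2. The one new stereocentre, C4, is controlled by C5: allylic 1,3-strain keeps H5 near the plane of C4=C19, C6 and C10 then lie on opposite faces, and C3, which hangs on C10, can reach only the C10 side. In that chair the C4 arm is axial on ring B, C18 becomes axial on ring A and C19 equatorial, that is cis to H5 and to the C10 methyl. The array is affordable because C7, C8 and C9 are sp2 centres, so no axial hydrogen of ring B meets C18, and because the other chair would force 6α-OTBS into the fold against C1 and C3. Chemoselectivity rests on potentials (enone and silyl ether are inert where enol ethers oxidise) and on a platinum cathode at which protons are reduced before the enone; both enol ether geometries converge because C19 is not stereogenic in 9.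

Step 7
Reactants: 9 cis-decalin bis(dimethyl acetal)
Product: 10 cis-decalin 2-ketone 19-aldehyde (6α-OTBS and enone retained)
Conditions: 50% aq. CF3CO2H, CH2Cl2, 0 °C
Reagents that add atoms: water, O
Why: Acid hydrolysis of acetals; the crowded C2 ketal ionises with relief of strain and the C19 acetal follows, while a hindered secondary TBS ether survives brief cold acid. C4 is quaternary, so the 1,4-dicarbonyl unit can neither epimerise nor form a furan.

Step 8
Reactants: 10 keto aldehyde
Product: 11 2α,19-diol (6α-OTBS and enone retained)
Conditions: NaBH4, MeOH/CH2Cl2 1:1, −78 to −40 °C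
Reagents that add atoms: none
Why: Cold borohydride in MeOH/CH2Cl2 reduces aldehydes and saturated ketones in preference to conjugated enones, and this enone is also flanked by C10 and the C8 methyl. In the favoured double chair (6α-OTBS equatorial and outside the fold) C18 and C9 are both axial on the α face of ring A and flank C2, so hydride comes from the β face and gives the 2α (axial) alcohol.

Step 9
Reactants: 11 2α,19-diol
Product: 12 19-acetate with free 2α-OH
Conditions: AcCl (1.1 equiv), 2,4,6-collidine, CH2Cl2, −78 °C
Reagents that add atoms: acetyl chloride, CC(=O)Cl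
Why: Selective acylation of a primary alcohol; O19 is primary and equatorially exposed, whereas the 2α-OH is axial between C18 and C9 and should react far more slowly.

Step 10
Reactants: 12 19-acetate
Product: 13 2α-triethylsilyl ether of 12
Conditions: Et3SiOTf, 2,6-lutidine, CH2Cl2, 0 °C
Reagents that add atoms: triethylsilyl triflate, CC[Si](CC)(CC)OS(=O)(=O)C(F)(F)F
Why: A small, reactive silyl triflate reaches the hindered axial alcohol. The ether keeps the hydroxy group from consuming hydride, triflating agent and borane in steps 11 to 13.

Step 11
Reactants: 13 fully protected enone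
Product: 15 C9 enol triflate with the C8=C9 alkene and C7H2, via lithium enolate 14 (not isolated)
Conditions: LiBH(s-Bu)3 (1.1 equiv), THF, −78 °C; then N-(5-chloropyridin-2-yl)bis(trifluoromethanesulfonyl)imide, −78 to 0 °C
Reagents that add atoms: N-(5-chloropyridin-2-yl)bis(trifluoromethanesulfonyl)imide, O=S(=O)(N(c1ccc(Cl)cn1)S(=O)(=O)C(F)(F)F)C(F)(F)F; lithium tri-sec-butylborohydride, [Li+].CCC(C)[BH-](C(C)CC)C(C)CC (lithium only in 14)
Why: Conjugate reduction of a β-unsubstituted cyclohexenone by a bulky borohydride, with O-triflation of the resulting enolate, is a known regiospecific route to enol triflates. The hindered C9 carbonyl disfavours 1,2-attack, the C6 oxygen is not β to the enolate carbon and cannot be expelled, and the acetate is inert at −78 °C.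

Step 12
Reactants: 15 enol triflate
Product: 16 C9-vinyl diene (C8=C9–C11=C12)
Conditions: CH2=CHSnBu3, Pd(PPh3)4 (5 mol%), LiCl (3 equiv), THF, 65 °C
Reagents that add atoms: tributyl(vinyl)stannane, C=C[Sn](CCCC)(CCCC)CCCC
Why: Stille coupling of an enol triflate; triflates of 2,6,6-trisubstituted cyclohexenyl type are established partners. The neutral conditions spare the acetate and both silyl ethers.

Step 13
Reactants: 16 diene; 17 4-bromofuran-2(5H)-one
Product: 19 2-O-TES 6-O-TBS ether of the target, via B-alkyl borane 18 (not isolated)
Conditions: 9-borabicyclo[3.3.1]nonane, THF, 0 °C to rt; then 17, PdCl2(dppf) (dppf = 1,1'-bis(diphenylphosphino)ferrocene, 5 mol%), AsPh3, Cs2CO3, DMF/H2O, rt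
Reagents that add atoms: 9-borabicyclo[3.3.1]nonane, C1CC2CCCC(C1)B2 (boron only in 18)
Why: The bulky borane adds anti-Markovnikov to the monosubstituted C11=C12 alkene and ignores the tetrasubstituted one. B-alkyl Suzuki–Miyaura coupling with the β-bromobutenolide then forms C12–C13 at room temperature, mild enough for the lactone and the neopentyl acetate.

Step 14
Reactants: 19 bis-silyl ether
Product: 20 CNP0201970.1, 19-acetoxy-2α,6α-dihydroxy-5β-H-labda-8,13-dien-15,16-olide
Conditions: HF·pyridine, pyridine/THF, 0 °C to rt
Reagents that add atoms: none
Why: Fluoride-induced desilylation in a weakly acidic medium removes both silyl groups. It avoids the basic conditions that would move the acetate or isomerise the butenolide.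

## Compound list

1 | 2,6-dimethyl-1,4-benzoquinone | CC1=CC(=O)C=C(C)C1=O | starting material
2 | (E)-2-methylpenta-1,3-diene | C=C(C)/C=C/C | starting material
3 | (4aR,5R,8aS)-2,5,7,8a-tetramethyl-4a,5,8,8a-tetrahydronaphthalene-1,4-dione | C[C@@H]1C=C(C)C[C@]2(C)C(=O)C(C)=CC(=O)[C@H]12 | intermediate
4 | (4S,4aR,5R,8aS)-4-hydroxy-2,5,7,8a-tetramethyl-4a,5,8,8a-tetrahydronaphthalen-1(4H)-one | C[C@@H]1C=C(C)C[C@]2(C)C(=O)C(C)=C[C@H](O)[C@H]12 | intermediate
5 | 6α-TBS ether of 4 | C[C@@H]1C=C(C)C[C@]2(C)C(=O)C(C)=C[C@H](O[Si](C)(C)C(C)(C)C)[C@H]12 | intermediate
6 | ring B keto aldehyde (C10 acetonyl arm, C5 1-oxopropan-2-yl arm, 6α-OTBS, all α) | O=C[C@@H](C)[C@H]1[C@@H](O[Si](C)(C)C(C)(C)C)C=C(C)C(=O)[C@@]1(C)CC(C)=O | intermediate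
7 | ring B bis(dimethyl acetal) | COC(OC)[C@@H](C)[C@H]1[C@@H](O[Si](C)(C)C(C)(C)C)C=C(C)C(=O)[C@@]1(C)CC(C)(OC)OC | intermediate
8 | ring B bis(methyl enol ether), key-step precursor | CO/C=C(C)/[C@H]1[C@@H](O[Si](C)(C)C(C)(C)C)C=C(C)C(=O)[C@@]1(C)CC(=C)OC | intermediate
9 | cis-decalin C2 ketal C19 acetal, key-step product | COC(OC)[C@@]1(C)CC(OC)(OC)C[C@]2(C)C(=O)C(C)=C[C@H](O[Si](C)(C)C(C)(C)C)[C@H]12 | intermediate
10 | cis-decalin 2-ketone 19-aldehyde | O=C[C@@]1(C)CC(=O)C[C@]2(C)C(=O)C(C)=C[C@H](O[Si](C)(C)C(C)(C)C)[C@H]12 | intermediate
11 | 2α,19-diol | OC[C@@]1(C)C[C@H](O)C[C@]2(C)C(=O)C(C)=C[C@H](O[Si](C)(C)C(C)(C)C)[C@H]12 | intermediate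
12 | 19-acetate, 2α-OH free | CC(=O)OC[C@@]1(C)C[C@H](O)C[C@]2(C)C(=O)C(C)=C[C@H](O[Si](C)(C)C(C)(C)C)[C@H]12 | intermediate
13 | 19-acetate 2α-TES ether enone | CC(=O)OC[C@@]1(C)C[C@H](O[Si](CC)(CC)CC)C[C@]2(C)C(=O)C(C)=C[C@H](O[Si](C)(C)C(C)(C)C)[C@H]12 | intermediate
14 | lithium C8=C9 enolate | CC(=O)OC[C@@]1(C)C[C@H](O[Si](CC)(CC)CC)C[C@]2(C)C([O-])=C(C)C[C@H](O[Si](C)(C)C(C)(C)C)[C@H]12.[Li+] | intermediate
15 | C9 enol triflate | CC(=O)OC[C@@]1(C)C[C@H](O[Si](CC)(CC)CC)C[C@]2(C)C(OS(=O)(=O)C(F)(F)F)=C(C)C[C@H](O[Si](C)(C)C(C)(C)C)[C@H]12 | intermediate
16 | C9-vinyl diene | CC(=O)OC[C@@]1(C)C[C@H](O[Si](CC)(CC)CC)C[C@]2(C)C(C=C)=C(C)C[C@H](O[Si](C)(C)C(C)(C)C)[C@H]12 | intermediate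
17 | 4-bromofuran-2(5H)-one | BrC1=CC(=O)OC1 | starting material
18 | C12 B-alkyl-9-borabicyclo[3.3.1]nonane | CC(=O)OC[C@@]1(C)C[C@H](O[Si](CC)(CC)CC)C[C@]2(C)C(CCB3C4CCCC3CCC4)=C(C)C[C@H](O[Si](C)(C)C(C)(C)C)[C@H]12 | intermediate
19 | 2-O-TES 6-O-TBS ether of the target | CC(=O)OC[C@@]1(C)C[C@H](O[Si](CC)(CC)CC)C[C@]2(C)C(CCC3=CC(=O)OC3)=C(C)C[C@H](O[Si](C)(C)C(C)(C)C)[C@H]12 | intermediate
20 | CNP0201970.1 | CC(=O)OC[C@@]1(C)C[C@H](O)C[C@]2(C)C(CCC3=CC(=O)OC3)=C(C)C[C@H](O)[C@H]12 | target

Total step count: 14. Longest linear sequence: 14 steps (from 1 and 2).

## Least certain steps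

**Step 6 (key step).**
- *What may go wrong:*
  - Attack of C3 on a fully substituted C4 in the less common endo mode may be slow, so methanol may capture the radical cation before the ring closes.
  - The very acid-labile 2-methoxyallyl group may add methanol in the acidic layer at the anode.
  - Face selectivity may be imperfect, because in the E enol ether only H19 enforces the allylic strain.
  - Partial loss of methanol from the crowded C2 ketal would be harmless, since step 7 converges.
- *Fallback:* it sets out from 6, isolated after the Me2S work-up of step 4.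
  - t-BuMe2SiOTf and Et3N in CH2Cl2 give the bis(tert-butyldimethylsilyl enol ether) F1.
  - Oxidation with (NH4)2Ce(NO3)6 (tetravalent cerium) and NaHCO3 in MeCN at −20 °C couples C3 with C4. This is the known oxidative cross-coupling of silyl enol ethers to 1,4-dicarbonyl compounds.
  - No nucleophilic solvent is present, both silyl groups are lost, and the route is rejoined at 10.

**Step 5.**
- *What may go wrong:*
  - The silyl triflate and amine may enolise the enone by removing H6. That would erase the C6 stereocentre on hydrolysis.
  - Some elimination towards C1 may occur.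
- *Fallback:* it removes the carbonyl group first and sets out from 7.
  - LiBH(s-Bu)3, then N-(5-chloropyridin-2-yl)bis(trifluoromethanesulfonyl)imide, give the ring B enol triflate bis(dimethyl acetal) F2.
  - Me3SiOTf and i-Pr2NEt give the enol triflate bis(methyl enol ether) F3.
  - Electrolysis as in step 6 gives the cis-decalin enol triflate bis(dimethyl acetal) F4.
  - Aqueous CF3CO2H gives the keto aldehyde F5.
  - NaBH4 gives the 2α,19-diol F6.
  - AcCl and collidine give the 19-acetate F7.
  - Et3SiOTf then rejoins the route at 15, in the same number of steps.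
  - The electron-poor enol triflate is neither enolisable nor oxidisable at the enol ether potential.

**Step 1.**
- *What may go wrong:*
  - Formation of a quaternary carbon may be slow at low temperature.
  - The uncatalysed background reaction, which has the opposite orientation and no induction, may then erode both regio- and enantioselectivity.
- *Fallback:* it sets out from 1 and 2.
  - BF3·OEt2 in CH2Cl2 at −20 °C, which enforces the same orientation, gives the racemic adduct F8.
  - Luche reduction gives the racemic 6α-alcohol F9.
  - Esterification with (S)-2-methoxy-2-phenylacetic acid (dicyclohexylcarbodiimide, 4-dimethylaminopyridine) gives the ester of 4, F10, and the ester of its mirror image, F11.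
  - The two esters are separated by chromatography or crystallisation.
  - K2CO3 in MeOH at 0 °C cleaves F10, and the route is rejoined at 4.

**Step 8.**
- *What may go wrong:*
  - The population of the two double chairs of 10 is not known. Hydride delivery to the α face, and thus poor or inverted selectivity at C2, cannot be excluded.
  - Slow reduction of the hindered ketone may also allow some attack on the enone.
- *Fallback:* it sets out from 10 and corrects C2 by inversion.
  - The borohydride step then gives the 2β,19-diol F12.
  - AcCl and collidine give the 2β-hydroxy 19-acetate F13.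
  - A Mitsunobu reaction (PPh3, diisopropyl azodicarboxylate, chloroacetic acid) gives the 2α-chloroacetate F14.
  - Thiourea and NaHCO3 in EtOH remove the chloroacetate without touching the acetate, which rejoins the route at 12.

## Further compounds

F1 | step 6 | bis(tert-butyldimethylsilyl enol ether) of 6 | CC(C)(C)[Si](C)(C)O/C=C(C)/[C@H]1[C@@H](O[Si](C)(C)C(C)(C)C)C=C(C)C(=O)[C@@]1(C)CC(=C)O[Si](C)(C)C(C)(C)C
F2 | step 5 | ring B enol triflate bis(dimethyl acetal) | COC(OC)[C@@H](C)[C@H]1[C@@H](O[Si](C)(C)C(C)(C)C)CC(C)=C(OS(=O)(=O)C(F)(F)F)[C@@]1(C)CC(C)(OC)OC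
F3 | step 5 | ring B enol triflate bis(methyl enol ether) | CO/C=C(C)/[C@H]1[C@@H](O[Si](C)(C)C(C)(C)C)CC(C)=C(OS(=O)(=O)C(F)(F)F)[C@@]1(C)CC(=C)OC
F4 | step 5 | cis-decalin enol triflate bis(dimethyl acetal) | COC(OC)[C@@]1(C)CC(OC)(OC)C[C@]2(C)C(OS(=O)(=O)C(F)(F)F)=C(C)C[C@H](O[Si](C)(C)C(C)(C)C)[C@H]12
F5 | step 5 | cis-decalin enol triflate 2-ketone 19-aldehyde | O=C[C@@]1(C)CC(=O)C[C@]2(C)C(OS(=O)(=O)C(F)(F)F)=C(C)C[C@H](O[Si](C)(C)C(C)(C)C)[C@H]12
F6 | step 5 | enol triflate 2α,19-diol | OC[C@@]1(C)C[C@H](O)C[C@]2(C)C(OS(=O)(=O)C(F)(F)F)=C(C)C[C@H](O[Si](C)(C)C(C)(C)C)[C@H]12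
F7 | step 5 | enol triflate 19-acetate, 2α-OH free | CC(=O)OC[C@@]1(C)C[C@H](O)C[C@]2(C)C(OS(=O)(=O)C(F)(F)F)=C(C)C[C@H](O[Si](C)(C)C(C)(C)C)[C@H]12
F8 | step 1 | racemic adduct (3 and its mirror image) | C[C@@H]1C=C(C)C[C@]2(C)C(=O)C(C)=CC(=O)[C@H]12.C[C@H]1C=C(C)C[C@@]2(C)C(=O)C(C)=CC(=O)[C@@H]12
F9 | step 1 | racemic 6α-alcohol (4 and its mirror image) | C[C@@H]1C=C(C)C[C@]2(C)C(=O)C(C)=C[C@H](O)[C@H]12.C[C@H]1C=C(C)C[C@@]2(C)C(=O)C(C)=C[C@@H](O)[C@@H]12
F10 | step 1 | (S)-2-methoxy-2-phenylacetate of 4 | C[C@@H]1C=C(C)C[C@]2(C)C(=O)C(C)=C[C@H](OC(=O)[C@@H](OC)c3ccccc3)[C@H]12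
F11 | step 1 | (S)-2-methoxy-2-phenylacetate of the mirror image of 4 | C[C@H]1C=C(C)C[C@@]2(C)C(=O)C(C)=C[C@@H](OC(=O)[C@@H](OC)c3ccccc3)[C@@H]12
F12 | step 8 | 2β,19-diol | OC[C@@]1(C)C[C@@H](O)C[C@]2(C)C(=O)C(C)=C[C@H](O[Si](C)(C)C(C)(C)C)[C@H]12
F13 | step 8 | 2β-hydroxy 19-acetate | CC(=O)OC[C@@]1(C)C[C@@H](O)C[C@]2(C)C(=O)C(C)=C[C@H](O[Si](C)(C)C(C)(C)C)[C@H]12
F14 | step 8 | 2α-chloroacetate 19-acetate | CC(=O)OC[C@@]1(C)C[C@H](OC(=O)CCl)C[C@]2(C)C(=O)C(C)=C[C@H](O[Si](C)(C)C(C)(C)C)[C@H]12
A1 | alternative 1 | cis-fused octalin C6 pinacolboronate | CC(=O)OC[C@@]1(C)C[C@H](O[Si](C)(C)C(C)(C)C)C[C@]2(C)C(CCOCc3ccc(OC)cc3)=C(C)C[C@H](B3OC(C)(C)C(C)(C)O3)[C@H]12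
A2 | alternative 2 | 2-O-TBS ether of the target | CC(=O)OC[C@@]1(C)C[C@H](O[Si](C)(C)C(C)(C)C)C[C@]2(C)C(CCC3=CC(=O)OC3)=C(C)C[C@H](O)[C@H]12
A3 | alternative 3 | cis-fused C6 ketone with C19 hydroxymethyl and C9 dioxolane | OC[C@@]1(C)C[C@H](O[Si](C)(C)C(C)(C)C)C[C@]2(C)C3(OCCO3)CCC(=O)[C@H]12
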